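Start from the balance of J: in Thursday's run Z and J together read 98.7% at 90.0 min, so within the scatter J lost is Z made. By the proposed steps, each Z also leaves a D that can hold a second G as E.

| setting | Thursday's | flask |
|---|---|---|
| J | 0.15 M | 0.074 M |
| G | 0.222 M (in portions, 2) | 0.222 M (in portions, 2) |
| remark | run made earlier; portions every 50 min | the portions of G follow each other after 50 min, the first at the start |
| time |  | 8.0 h |

Thursday's run (percent of the J charged)

| time / min | Z / % | J / % |
|---|---|---|
| 8.00 | 3.3 | 96.1 |
| 25.0 | 6.2 | 94.3 |
| 40.0 | 10.4 | 90.3 |
| 60.0 | 16.3 | 84.2 |
| 90.0 | 26.2 | 72.5 |

(standard deviation of a reading: 1 percentage point)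

* where most of what was charged as J, at 8.0 h is found (Z / J)
* the largest share itself, whichever of these holds it, in percent of the J charged

Replace the falling [G] by its mean and J decays as a pseudo-first-order species: ln(J charged / J left) equals k times mean [G] times time. Thursday's reading at 40.0 min comes before its second portion. If every D holds a G, the mean there is the first portion less the J lost, so k is 0.0264 M⁻¹ min⁻¹. But that loss is 9.70% with a scatter of 1 percentage point, so k is a rough reading.

In your flask, the full charge overstates the mean: the second portion is absent for 50 min, which leaves a time-averaged charge of 0.210 M. If every D holds a G, two G leave the free pool per Z. A straight line would put mean conversion at 0.5 of its final value, but conversion bends over, so take a parabola's 0.667. That subtracts 1.33 times [J] charged times the final Z share, which is itself unknown. Assuming full conversion gives 75.8%, that gives 82.1%, and that gives 80.7%. So I take 0.131 M as the mean free [G], the time-average of unbound G, and Z at 81.0%. If D held no G, the same k would give 88.5%.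

The forecast says Z at 83%, above my figure, and its ground is “Either way, Z dominates”.

The flask gives Z at 81.4%, with J at 18.6%.

    G + D ⇌ E, settled at all times (K = 570 M⁻¹)
    J + G → D + Z (k = 1.60 M⁻¹ h⁻¹)

Through k, that J asks for a mean free [G] of 0.133 M, against my 0.131 M. Now charge 0.38 M of G, all else held. The same reckoning gives a mean free [G] of 0.265 M and Z at 96.5%. That neighbouring flask ends with Z at 96.2% and J at 3.76%.

The data were computed from invented constants, and the scatter is random.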